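The angular C1 methyl is read as half of a cyclopropane. A methylene is added across C1=C5, the bond shared by the five-membered ring A and the seven-membered ring B, and the C5–CH2 bond is cut later through a C6 ketone. The key step builds quaternary C1 and fixes both ring-fusion carbons in one operation. It exploits the fact that the C1 methyl sits on the face of ring A that carries the C2 and C4 oxygens, so a zinc carbenoid anchored on the C4 hydroxyl delivers the methylene there. The precursor is a hydroazulene 1(5),8-diene with free tertiary C4–OH, C2–OTBS and C6–OTES, closed by metathesis.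

Key step: step 9

Remark 1 (numbering): terpene numbering is used: C1 quaternary ring-fusion carbon (methyl), C2 (angelate), C3, C4 (hydroxyl and isopropyl), C5 (ring-fusion CH), C6 (anisoate), C7, C8 (methyl)=C9, C10; ring A = C1–C5, ring B = C1, C5–C10; β is the face of ring A with the C2 and C4 oxygens and the C1 methyl, α the face of the isopropyl group and H5.

Remark 2 (locants): with von Baeyer locants diene 14 is a 4-methyl-8-isopropylbicyclo[5.3.0]deca-1(7),3-diene with its oxygens on C6, C8 and C10; the locants 2, 4 and 6 for the oxygens hold only in the terpene numbering.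

Remark 3 (assumption): step 6 is expected to give both C6 epimers; they are carried on together and converge at ketone 19, and compounds 12–14 and 16–18 are written as the 6α-oxygen epimer.

Remark 4 (precursor design): the C2 oxygen enters as a TBS ether and the C6 oxygen is capped as the more labile TES ether. After the key step C6 alone can then be unmasked and oxidised. This avoids a cyclic acetal across the C2/C4 diol, which would share its face with the cyclopropane, and avoids any selective silylation between two secondary allylic hydroxyls.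

Step 1
Reactants: 1 (R)-4-(tert-butyldimethylsilyloxy)cyclopent-2-en-1-one; 2 allylmagnesium bromide
Product: 3 (3R,4R)-3-allyl-4-(tert-butyldimethylsilyloxy)-1-(trimethylsilyloxy)cyclopent-1-ene (allyl trans to OTBS)
Conditions: allylMgBr (1.3 equiv), CuBr·SMe2 (1.3 equiv), TMSCl (2.5 equiv), THF, −78 °C; Et3N, pentane, cold aq NaHCO3
Reagents that add atoms: allylmagnesium bromide 2 C=CC[Mg]Br; chlorotrimethylsilane C[Si](C)(C)Cl
Why: Copper-mediated conjugate allylation with chlorosilane trapping should add the allyl group anti to the silyloxy group and fix the enolate as the C1=C2 enol silane before it can equilibrate and expel the silyloxy group; the new centre is controlled by the existing one and is removed again in step 2.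

Step 2
Reactants: 3 (3R,4R)-3-allyl-4-(tert-butyldimethylsilyloxy)-1-(trimethylsilyloxy)cyclopent-1-ene
Product: 4 (R)-3-allyl-4-(tert-butyldimethylsilyloxy)cyclopent-2-en-1-one
Conditions: Pd(OAc)2 (1.05 equiv), MeCN, 23 °C
Reagents that add atoms: none
Why: Saegusa–Ito oxidation, in which the divalent palladium enolate undergoes β-hydride elimination towards the allyl-bearing carbon, should regenerate the enone with the allyl group on the β-carbon while the silyloxy stereocentre is untouched.

Step 3
Reactants: 4 (R)-3-allyl-4-(tert-butyldimethylsilyloxy)cyclopent-2-en-1-one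
Product: 5 (R)-3-allyl-4-(tert-butyldimethylsilyloxy)-2-iodocyclopent-2-en-1-one
Conditions: I2 (1.5 equiv), pyridine/CH2Cl2 (1:1), DMAP (0.2 equiv), 0 → 23 °C; aq Na2S2O3
Reagents that add atoms: iodine II
Why: α-Iodination of an enone by the addition–iodination–elimination sequence (amine adds at the β-carbon, the enolate is iodinated, the amine leaves) functionalises only the α-carbon under conditions mild enough for the γ-silyloxy group, and any reversible iodine uptake by the terminal alkene is undone on thiosulfate work-up.

Step 4
Reactants: 5 (R)-3-allyl-4-(tert-butyldimethylsilyloxy)-2-iodocyclopent-2-en-1-one; 6 isopropylmagnesium chloride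
Product: 7 (1R,4R)-3-allyl-4-(tert-butyldimethylsilyloxy)-2-iodo-1-isopropylcyclopent-2-en-1-ol (hydroxyl cis to OTBS)
Conditions: CeCl3 (anhydrous, 1.6 equiv), iPrMgCl (1.5 equiv), THF, −78 °C; aq NH4Cl
Reagents that add atoms: isopropylmagnesium chloride 6 CC(C)[Mg]Cl
Why: The organocerium reagent should add 1,2 to the hindered, enolisable iodoenone without enolisation, reduction or iodine–metal exchange, and it approaches the face opposite the bulky silyloxy group, so the new tertiary hydroxyl (future C4–OH) ends up cis to the future C2 oxygen.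

Step 5
Reactants: 7 (1R,4R)-3-allyl-4-(tert-butyldimethylsilyloxy)-2-iodo-1-isopropylcyclopent-2-en-1-ol; 8 N,N-dimethylformamide
Product: 10 (3R,5R)-2-allyl-3-(tert-butyldimethylsilyloxy)-5-hydroxy-5-isopropylcyclopent-1-ene-1-carbaldehyde, via dilithio alkoxide 9 (not isolated)
Conditions: t-BuLi (3.1 equiv), Et2O, −78 °C; DMF (4 equiv), −78 → 0 °C; aq NH4Cl
Reagents that add atoms: N,N-dimethylformamide 8 CN(C)C=O
Why: Deprotonation of the hydroxyl and iodine–lithium exchange are faster than any allylic deprotonation at −78 °C, and the alkenyllithium is formylated by DMF (Bouveault-type formylation) to give the C6 aldehyde carbon; no stereocentre is formed.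

Step 6
Reactants: 10 (3R,5R)-2-allyl-3-(tert-butyldimethylsilyloxy)-5-hydroxy-5-isopropylcyclopent-1-ene-1-carbaldehyde; 11 2-methylallylmagnesium chloride
Product: 12 (1R,4R)-3-allyl-4-(tert-butyldimethylsilyloxy)-2-[(1S)-1-hydroxy-3-methylbut-3-en-1-yl]-1-isopropylcyclopent-2-en-1-ol (drawn C6 epimer)
Conditions: 2-methylallylMgCl (2.5 equiv), THF, −78 → 0 °C; aq NH4Cl
Reagents that add atoms: 2-methylallylmagnesium chloride 11 CC(=C)C[Mg]Cl
Why: Allylic Grignard reagents add 1,2 to enals through a six-membered transition state after one equivalent has deprotonated the tertiary hydroxyl, which avoids the enolisable 3-methylbut-3-enal as an electrophile; the C6 carbinol centre is not controlled and need not be, since it is oxidised in step 11.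

Step 7
Reactants: 12 (1R,4R)-3-allyl-4-(tert-butyldimethylsilyloxy)-2-[(1S)-1-hydroxy-3-methylbut-3-en-1-yl]-1-isopropylcyclopent-2-en-1-ol
Product: 13 C6 triethylsilyl ether of 12
Conditions: Et3SiCl (1.2 equiv), imidazole, DMF, 0 °C
Reagents that add atoms: chlorotriethylsilane CC[Si](Cl)(CC)CC
Why: Silylation with a chlorosilane and imidazole takes the secondary allylic hydroxyl and leaves the hindered tertiary one, giving a C6 ether that can later be removed beside the C2 TBS ether.

Step 8
Reactants: 13 C6 triethylsilyl ether of 12
Product: 14 ring-closed 1(5),8-diene: 2β-OTBS 4β-OH 4α-isopropyl 6α-OTES 8-methyl hydroazulene (precursor of the key step)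
Conditions: second-generation Grubbs catalyst (H2IMes)(PCy3)Cl2Ru=CHPh (5 mol %), CH2Cl2 (5 mM), 40 °C
Reagents that add atoms: none
Why: Ring-closing metathesis between the monosubstituted and the 1,1-disubstituted alkene, held cis on the cyclopentene, should close ring B with loss of ethene and give the trisubstituted C8=C9 alkene, while the tetrasubstituted ring alkene is inert to the ruthenium carbene.

Step 9
Reactants: 14 ring-closed 1(5),8-diene (2β-OTBS 4β-OH 6α-OTES); 15 diiodomethane
Product: 17 C1/C5 β-methylene adduct of 14 (cyclopropane fused across the ring-fusion bond), via ethylzinc alkoxide 16 (not isolated)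
Conditions: Et2Zn (1.1 equiv), CH2Cl2, 0 °C, 15 min; then premixed Et2Zn (2 equiv)/CH2I2 (4 equiv), 0 → 23 °C; aq NH4Cl
Reagents that add atoms: diiodomethane 15 ICI
Why: Et2Zn converts the tertiary C4 hydroxyl into its ethylzinc alkoxide 16 with loss of ethane; the alkoxide binds the iodomethylzinc carbenoid, which transfers CH2 to C1=C5 through the butterfly transition state and forms C1–CH2 and C5–CH2 together. This is the Furukawa variant of the hydroxyl-directed Simmons–Smith cyclopropanation, a reaction type established for tetrasubstituted alkenes that carry a tertiary allylic hydroxyl. The three-membered ring closes by a concerted, suprafacial [2+1] addition of the methylene to the π bond without an open intermediate. Both new stereocentres, quaternary C1 and C5, are set by delivery from the zinc alkoxide on the β face of ring A, the face that also carries the C2 oxygen, while the isopropyl group on C4 screens the α face. The step needs facial selectivity and chemoselectivity over C8=C9: the first rests on the tethered delivery (the C2 silyl ether lies on the same face, but its silyl group can turn outward), and the second rests on C1=C5 being the only alkene within reach of the alkoxide, since the C6 oxygen is silylated and C8=C9 has no free allylic hydroxyl.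

Step 10
Reactants: 17 C1/C5 β-methylene adduct of 14
Product: 18 cyclopropane 4β,6-diol (C2–OTBS retained)
Conditions: HF·pyridine, pyridine, THF, 0 °C
Reagents that add atoms: none
Why: Buffered fluoride cleaves the secondary triethylsilyl ether much faster than the secondary tert-butyldimethylsilyl ether, and the non-ionising medium spares the two cyclopropylcarbinyl alcohols.

Step 11
Reactants: 18 cyclopropane 4β,6-diol (C2–OTBS retained)
Product: 19 C6 cyclopropyl ketone (4β-OH; C2–OTBS)
Conditions: Dess–Martin periodinane, NaHCO3, CH2Cl2, 0 → 23 °C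
Reagents that add atoms: none
Why: Dess–Martin oxidation under buffered conditions converts the only secondary hydroxyl into the ketone, the tertiary hydroxyl cannot be oxidised, and both C6 epimers converge on one compound.

Step 12
Reactants: 19 C6 cyclopropyl ketone
Product: 22 trans-fused C6 ketone (C1β-methyl; H5α; 4β-OH; C2–OTBS), via lithium enolate 20 (not isolated), via cis-fused ketone 21 (not isolated)
Conditions: Li (6 equiv), NH3(l)/THF, −78 °C, 15 min; isoprene; solid NH4Cl; crude: DBU (0.2 equiv), toluene, 23 °C
Reagents that add atoms: none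
Why: In this dissolving-metal cleavage of a conjugated cyclopropyl ketone the ketyl opens the bond that overlaps best with the carbonyl π system and leads to the less substituted carbanion, namely C5–CH2 (external to both rings), which gives the C1 methyl and the C5=C6 enolate, and mild base equilibration of the protonated ketone through its enolate should settle on the trans-fused epimer, in which C6 is cis to the small, hydrogen-bonding C4 hydroxyl and not to the isopropyl group.

Step 13
Reactants: 22 trans-fused C6 ketone
Product: 23 4β,6α-diol (C2–OTBS)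
Conditions: Me4NBH(OAc)3 (5 equiv), MeCN/AcOH (1:1), −30 → 0 °C
Reagents that add atoms: none
Why: In this Evans–Saksena reduction the C4 hydroxyl exchanges onto boron and delivers hydride to the C6 carbonyl through a six-membered transition state, which is possible only from the side of ring B on which C4 sits, so the 1,3-anti diol with the 6α-hydroxyl of the target should result.

Step 14
Reactants: 23 4β,6α-diol (C2–OTBS); 24 4-methoxybenzoyl chloride
Product: 25 C6 4-methoxybenzoate of 23
Conditions: 4-MeOC6H4COCl (1.5 equiv), pyridine, DMAP (0.1 equiv), CH2Cl2, 0 → 23 °C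
Reagents that add atoms: 4-methoxybenzoyl chloride 24 COc1ccc(cc1)C(Cl)=O
Why: Nucleophile-catalysed acylation takes the only secondary hydroxyl, and the hindered tertiary C4 hydroxyl does not react.

Step 15
Reactants: 25 C6 4-methoxybenzoate of 23
Product: 26 2β,4β-diol 6α-(4-methoxybenzoate)
Conditions: HF·pyridine, THF, 0 → 23 °C
Reagents that add atoms: none
Why: Fluoride-induced cleavage of the silicon–oxygen bond frees the C2 hydroxyl, and the aryl ester, the trisubstituted alkene and the tertiary alcohol are inert to this weakly acidic fluoride source.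

Step 16
Reactants: 26 2β,4β-diol 6α-(4-methoxybenzoate); 27 angelic acid
Product: 29 target CNP0204191.1, via angelic 2,4,6-trichlorobenzoic anhydride 28 (not isolated)
Conditions: angelic acid (3 equiv), 2,4,6-Cl3C6H2COCl (3 equiv), Et3N (6 equiv), toluene, 23 °C, 2 h; then 26, 80 °C
Reagents that add atoms: angelic acid 27 C/C=C(/C)C(=O)O
Why: Yamaguchi-type esterification through the mixed anhydride, run without a nucleophilic catalyst so that the Z alkene of the angeloyl group is not isomerised, should acylate the secondary C2 hydroxyl only, the tertiary C4 hydroxyl being too hindered.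

Compound list
1 | (R)-4-(tert-butyldimethylsilyloxy)cyclopent-2-en-1-one | O=C1C=C[C@H](O[Si](C)(C)C(C)(C)C)C1 | starting material
2 | allylmagnesium bromide | C=CC[Mg]Br | starting material
3 | (3R,4R)-3-allyl-4-(tert-butyldimethylsilyloxy)-1-(trimethylsilyloxy)cyclopent-1-ene | C=CC[C@@H]1C=C(O[Si](C)(C)C)C[C@H]1O[Si](C)(C)C(C)(C)C | intermediate
4 | (R)-3-allyl-4-(tert-butyldimethylsilyloxy)cyclopent-2-en-1-one | C=CCC1=CC(=O)C[C@H]1O[Si](C)(C)C(C)(C)C | intermediate
5 | (R)-3-allyl-4-(tert-butyldimethylsilyloxy)-2-iodocyclopent-2-en-1-one | C=CCC1=C(I)C(=O)C[C@H]1O[Si](C)(C)C(C)(C)C | intermediate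
6 | isopropylmagnesium chloride | CC(C)[Mg]Cl | starting material
7 | (1R,4R)-3-allyl-4-(tert-butyldimethylsilyloxy)-2-iodo-1-isopropylcyclopent-2-en-1-ol | C=CCC1=C(I)[C@](O)(C(C)C)C[C@H]1O[Si](C)(C)C(C)(C)C | intermediate
8 | N,N-dimethylformamide | CN(C)C=O | starting material
9 | dilithio species from 7 (lithium alkoxide; lithium in place of iodine) | C=CCC1=C([Li])[C@](O[Li])(C(C)C)C[C@H]1O[Si](C)(C)C(C)(C)C | intermediate (not isolated)
10 | (3R,5R)-2-allyl-3-(tert-butyldimethylsilyloxy)-5-hydroxy-5-isopropylcyclopent-1-ene-1-carbaldehyde | C=CCC1=C(C=O)[C@](O)(C(C)C)C[C@H]1O[Si](C)(C)C(C)(C)C | intermediate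
11 | 2-methylallylmagnesium chloride | CC(=C)C[Mg]Cl | starting material
12 | (1R,4R)-3-allyl-4-(tert-butyldimethylsilyloxy)-2-[(1S)-1-hydroxy-3-methylbut-3-en-1-yl]-1-isopropylcyclopent-2-en-1-ol | C=CCC1=C([C@@H](O)CC(C)=C)[C@](O)(C(C)C)C[C@H]1O[Si](C)(C)C(C)(C)C | intermediate
13 | C6 triethylsilyl ether of 12 | C=CCC1=C([C@@H](O[Si](CC)(CC)CC)CC(C)=C)[C@](O)(C(C)C)C[C@H]1O[Si](C)(C)C(C)(C)C | intermediate
14 | hydroazulene 1(5),8-diene: 2β-OTBS 4β-OH 4α-isopropyl 6α-OTES 8-methyl (precursor of the key step) | CC(C)(C)[Si](C)(C)O[C@@H]1C[C@@](O)(C(C)C)C2=C1CC=C(C)C[C@@H]2O[Si](CC)(CC)CC | intermediate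
15 | diiodomethane | ICI | starting material
16 | ethylzinc alkoxide of 14 (zinc on the C4 oxygen) | CC(C)(C)[Si](C)(C)O[C@@H]1C[C@@](O[Zn]CC)(C(C)C)C2=C1CC=C(C)C[C@@H]2O[Si](CC)(CC)CC | intermediate (not isolated)
17 | cyclopropane-fused hydroazulene: β-methylene across C1/C5; 2β-OTBS 4β-OH 6α-OTES (product of the key step) | CC(C)(C)[Si](C)(C)O[C@@H]1C[C@@](O)(C(C)C)[C@]23C[C@]12CC=C(C)C[C@@H]3O[Si](CC)(CC)CC | intermediate
18 | cyclopropane 4β,6-diol with 2β-OTBS | CC(C)(C)[Si](C)(C)O[C@@H]1C[C@@](O)(C(C)C)[C@]23C[C@]12CC=C(C)C[C@@H]3O | intermediate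
19 | C6 cyclopropyl ketone with 4β-OH and 2β-OTBS | CC(C)(C)[Si](C)(C)O[C@@H]1C[C@@](O)(C(C)C)[C@]23C[C@]12CC=C(C)CC3=O | intermediate
20 | dilithium C5=C6 enolate C4 alkoxide (C1 methyl in place) | CC(C)(C)[Si](C)(C)O[C@@H]1C[C@@](O[Li])(C(C)C)C2=C(O[Li])CC(C)=CC[C@]21C | intermediate (not isolated)
21 | cis-fused C6 ketone (H5β; C5 epimer of 22) | CC(C)(C)[Si](C)(C)O[C@@H]1C[C@@](O)(C(C)C)[C@H]2C(=O)CC(C)=CC[C@]21C | intermediate (not isolated)
22 | trans-fused C6 ketone: C1β-methyl H5α 4β-OH 2β-OTBS | CC(C)(C)[Si](C)(C)O[C@@H]1C[C@@](O)(C(C)C)[C@@H]2C(=O)CC(C)=CC[C@]21C | intermediate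
23 | 4β,6α-diol with 2β-OTBS | CC(C)(C)[Si](C)(C)O[C@@H]1C[C@@](O)(C(C)C)[C@@H]2[C@@H](O)CC(C)=CC[C@]21C | intermediate
24 | 4-methoxybenzoyl chloride | COc1ccc(cc1)C(Cl)=O | starting material
25 | 6α-(4-methoxybenzoate) with 4β-OH and 2β-OTBS | CC(C)(C)[Si](C)(C)O[C@@H]1C[C@@](O)(C(C)C)[C@@H]2[C@@H](OC(=O)c3ccc(OC)cc3)CC(C)=CC[C@]21C | intermediate
26 | 2β,4β-diol 6α-(4-methoxybenzoate) | O[C@@H]1C[C@@](O)(C(C)C)[C@@H]2[C@@H](OC(=O)c3ccc(OC)cc3)CC(C)=CC[C@]21C | intermediate
27 | angelic acid, (Z)-2-methylbut-2-enoic acid | C/C=C(/C)C(=O)O | starting material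
28 | angelic 2,4,6-trichlorobenzoic anhydride | C/C=C(/C)C(=O)OC(=O)c1c(Cl)cc(Cl)cc1Cl | intermediate (not isolated)
29 | CNP0204191.1, (1R,3R,3aS,4S,8aR)-3-hydroxy-4-(4-methoxybenzoyloxy)-6,8a-dimethyl-3-isopropyl-1,2,3,3a,4,5,8,8a-octahydroazulen-1-yl (Z)-2-methylbut-2-enoate | C/C=C(/C)C(=O)O[C@@H]1C[C@@](O)(C(C)C)[C@@H]2[C@@H](OC(=O)c3ccc(OC)cc3)CC(C)=CC[C@]21C | target

Total step count: 16. Longest linear sequence: 16 steps (1 to 29).

Steps most likely to fail

Step 9. The methylene transfer may stall on the hindered tetrasubstituted alkene, which three allylic oxygens deactivate inductively, and the C2 silyl ether may slow delivery on the β face. With prolonged exposure to excess carbenoid, slow cyclopropanation of C8=C9 or O-methylation of the zinc alkoxide may set in. The fallback changes the directing array, not the reagent: both ring A hydroxyls are freed so that two zinc alkoxides on the β face deliver the methylene. It sets out from 12. Acetylation of the C6 hydroxyl (Ac2O, pyridine, DMAP) gives the monocyclic C6 acetate F1, and ring-closing metathesis as in step 8 gives the bicyclic diene acetate F2. HF·pyridine then removes the C2 silyl group to give the free 2β,4β-diol acetate F3, and Et2Zn/CH2I2 should give the cyclopropane diol acetate F4. The secondary C2 hydroxyl is re-silylated (TBSCl, imidazole) to the silyl ether acetate F5, and K2CO3 in methanol removes the acetate, which returns the route to 18.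

Step 12. Protonation of the enolate may take place on the β face and give the cis ring fusion. The equilibration may then be slow, or may open ring A by retro-aldol cleavage through the free C4 hydroxyl, and excess metal may over-reduce the carbonyl during the quench. The fallback masks the tertiary hydroxyl before the reductive opening. From 19, TMSOTf and 2,6-lutidine give the C4 trimethylsilyl ether ketone F6. Li/NH3 as before is followed by a quench with 2,6-di-tert-butyl-4-methylphenol, which should protonate C5 from the α face now that the β face carries OTMS, CH3 and OTBS. Base equilibration (DBU, warm toluene) is then safe because the retro-aldol path is closed, and should give the trans-fused silyl ether ketone F7. Buffered HF·pyridine at 0 °C removes the trimethylsilyl group selectively and returns the route to 22.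

Step 13. The hindered tertiary hydroxyl may fail to exchange onto boron, so that the reduction is slow or proceeds by external hydride attack on the more open α face and gives the C6 epimer. The fallback sets C6 by inversion instead of delivery. From 22, NaBH4 (MeOH, 0 °C) should attack from the α face and give the 6β-alcohol F8. Mitsunobu esterification with 4-methoxybenzoic acid (PPh3, diisopropyl azodicarboxylate, toluene) then installs the ester with inversion and returns the route to 25, which makes step 14 unnecessary.

Further compounds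
F1 | step 9 | C6 acetate of 12 | C=CCC1=C([C@@H](OC(C)=O)CC(C)=C)[C@](O)(C(C)C)C[C@H]1O[Si](C)(C)C(C)(C)C
F2 | step 9 | hydroazulene 1(5),8-diene with 2β-OTBS 4β-OH 6α-OAc | CC(C)(C)[Si](C)(C)O[C@@H]1C[C@@](O)(C(C)C)C2=C1CC=C(C)C[C@@H]2OC(C)=O
F3 | step 9 | hydroazulene 1(5),8-diene-2β,4β-diol 6α-acetate | O[C@@H]1C[C@@](O)(C(C)C)C2=C1CC=C(C)C[C@@H]2OC(C)=O
F4 | step 9 | cyclopropane-fused 2β,4β-diol 6α-acetate | O[C@@H]1C[C@@](O)(C(C)C)[C@]23C[C@]12CC=C(C)C[C@@H]3OC(C)=O
F5 | step 9 | cyclopropane-fused 4β-ol with 2β-OTBS 6α-OAc | CC(C)(C)[Si](C)(C)O[C@@H]1C[C@@](O)(C(C)C)[C@]23C[C@]12CC=C(C)C[C@@H]3OC(C)=O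
F6 | step 12 | C4 trimethylsilyl ether of cyclopropyl ketone 19 | CC(C)(C)[Si](C)(C)O[C@@H]1C[C@@](O[Si](C)(C)C)(C(C)C)[C@]23C[C@]12CC=C(C)CC3=O
F7 | step 12 | C4 trimethylsilyl ether of trans-fused ketone 22 | CC(C)(C)[Si](C)(C)O[C@@H]1C[C@@](O[Si](C)(C)C)(C(C)C)[C@@H]2C(=O)CC(C)=CC[C@]21C
F8 | step 13 | 4β,6β-diol with 2β-OTBS (C6 epimer of 23) | CC(C)(C)[Si](C)(C)O[C@@H]1C[C@@](O)(C(C)C)[C@@H]2[C@H](O)CC(C)=CC[C@]21C
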